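The numbers in the tables come from a simulation from invented constants, noise included.

In a one-step world, substrate and reagent would give open intermediate and the flask would then hold it flat after one short time constant. You asked for a quick number, with the hunch that maple, the coldest flask, holds the most. Here is our reckoning.

| flask | substrate | partner | reagent | temperature | remark | time |
|---|---|---|---|---|---|---|
| epsilon | 0.34 mM | 0.45 mM | 1 mM | 65 °C | run made earlier |  |
| theta | 0.75 mM | 0.45 mM | 1 mM | 98 °C | run made earlier |  |
| zeta | 0.50 mM | 0.90 mM | 1 mM | 65 °C | run made earlier |  |
| larch | 0.50 mM | 0.450 mM | 1.00 mM | 80 °C |  | 6.0 min |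
| maple | 0.50 mM | 0.450 mM | 1.00 mM | 50 °C |  | 6.0 min |
| birch | 0.50 mM | 0.450 mM | 1.00 mM | 110 °C |  | 6.0 min |

- epsilon (time / min: open intermediate / %, target / %): 2.00: 96.1, 1.9; 4.00: 93.1, 4.3; 8.00: 84.3, 8.9; 12.0: 77.6, 11.2
- theta (time / min: open intermediate / %, target / %): 0.333: 91.6, 1.8; 0.833: 90.8, 2.3; 1.50: 86.3, 3.3; 2.50: 81.4, 2.4
- zeta (time / min: open intermediate / %, target / %): 1.00: 88.4, 1.0; 2.00: 93.4, 2.0; 5.00: 86.8, 4.2; 12.0: 73.8, 2.9

(standard deviation of a reading: 0.5 percentage points)

- the best flask by amount of open intermediate, in percent of the substrate charged; "all alike" if 1.5 percentage points covers them all (larch / maple / birch / all alike)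
- amount of open intermediate at the end, in percent of the substrate charged, larch
- amount of open intermediate at the end, in percent of the substrate charged, maple
- amount of open intermediate at the end, in percent of the substrate charged, birch



1. The runs show a fast rise, then a slow fall. In the zeta run, open intermediate reads 88.4 % after 1.00 min, early against the 6.0 min asked.

2. We take that fast step as finished, assume one reagent per substrate, and reckon with what it leaves. The free reagent is the reagent charge minus the substrate charge, 0.500 mM. Larch, maple and birch share this charge. While it is positive, the ceiling for open intermediate is the whole substrate charge; when negative, the ceiling is reagent charge over substrate charge.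

3. Heat does not raise that ceiling, so we look at how much is lost below it. Read as first-order decay, the fall has a time constant of 43.9 min in the epsilon run at 65 °C and 18.4 min in the theta run at 98 °C. These are readings, from different charges.

4. We therefore commit to maple, the coldest flask, provided its fast step still finishes in time, and we expect birch to hold least.

The forecast gives maple, with 79 % for larch, 89 % for maple and 59 % for birch: “Maple should hold the most”.

The flasks give maple, with 75.3 % for larch, 96.8 % for maple and 53.0 % for birch, so our order holds.

    substrate + reagent → open intermediate (k = 150 L mol⁻¹ s⁻¹, Ea = 54.0 kJ mol⁻¹)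
    reagent + partner → second intermediate (k = 13.0 L mol⁻¹ s⁻¹, Ea = 54.0 kJ mol⁻¹)
    open intermediate + second intermediate → target (k = 6.60 L mol⁻¹ s⁻¹, Ea = 68.0 kJ mol⁻¹)
    2 second intermediate → homo product (k = 8.00 L mol⁻¹ s⁻¹, Ea = 50.0 kJ mol⁻¹)
    partner + target → over-reaction product (k = 54.0 L mol⁻¹ s⁻¹, Ea = 62.0 kJ mol⁻¹)
    substrate + target → side product (k = 180 L mol⁻¹ s⁻¹, Ea = 40.0 kJ mol⁻¹)
    (constants at 80 °C)

The free reagent of 0.500 mM does not stay idle: with partner it makes second intermediate, which consumes open intermediate. Take away what the temperature does to the step from open intermediate and second intermediate to target, and the gap between birch and maple shrinks from 44 percentage points to 0.03 points, the largest single effect of temperature on that gap.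

The neighbour of larch charged with 0.25 mM of reagent has a free reagent of −0.250 mM, so reagent is the limiting reagent and the ceiling is 50.0 %. It gives 43.7 % at 6.00 min, with reagent at 0 % and 53.5 % of the substrate left.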